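**Retrosynthetic overview**
1. Ca–Cb: enantioconvergent Ni-catalysed coupling of a racemic 1-chloroethyl pyranone (ring A, from 1) with an (E)-alkenyl bromide; this is the last C–C bond.
2. Cf–Cg: lateral (vinylogous) lithium aldol of the ring B pyranone onto a 2,3-anti α-methyl-β-silyloxy aldehyde.
3. Ch–Ci (key step): catalytic enantioselective vinylogous Mukaiyama aldol of the symmetric heteroaromatic γ-pyrone 1 with propanal, through its dearomatised methylenepyran.
4. Cd/Ce: Brown anti-crotylation of (E)-3-bromo-2-methylacrolein, then cleavage of the vinyl group to the aldehyde.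
5. Rings: none is built. Both pyranones come from 1; ring B is elaborated first (steps 1 and 6), ring A is attached last (step 8).

Chain labels: ring A–Ca(H)(Me)–Cb=Cc(Me)–Cd(OH)–Ce(H)(Me)–Cf(OH)–Cg(H)(Me)–ring B–Ch(H)(Me)–Ci(OH)–Et. Target: Ca S, Cb=Cc E, Cd S, Ce S, Cf S, Cg S, Ch R, Ci R.

Assumption: 1 is bought as a catalogue γ-pyrone (otherwise one step from pentan-3-one and propanoic acid in polyphosphoric acid).

**Step 1**
Reactants: 1 2,6-diethyl-3,5-dimethyl-4H-pyran-4-one; 2 propanal
Product: 4 2-ethyl-6-[(2R,3R)-3-hydroxypentan-2-yl]-3,5-dimethyl-4H-pyran-4-one, via silyl dienol ether 3 (not isolated)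
Conditions: TBSOTf, Et3N, CH2Cl2, 0 °C; pentane, filter; then 2, SiCl4, (S,S)-binaphthyldiamine-derived bisphosphoramide with pentane-1,5-diyl tether (5 mol%), i-Pr2NEt (cat.), CH2Cl2, −78 °C; aq. NaHCO3
Reagents that add atoms: none
Why: Proposed new method: O-silylation of 1 gives a 4-silyloxypyrylium ion that Et3N deprotonates at one of the two equivalent ethyl CH2 groups to the dearomatised (Z)-methylenepyran 3, which attacks propanal bound to the chiral phosphoramide–SiCl3 cation at its exocyclic carbon through an open transition state and thereby restores the pyranone; the catalyst selects the Si face of the aldehyde (Ci R) and the arrangement with the aldehyde ethyl group anti to the pyran ring gives the Ch/Ci anti isomer (Ch R); closest known reaction type: Lewis-base-activated SiCl4 vinylogous Mukaiyama aldol of γ-methyl silyl dienol ethers, which is anti-selective with high ee (catalyst antipode assigned by analogy, to be confirmed by Mosher analysis of 4).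

**Step 2**
Reactants: 5 2-methylprop-2-enal
Product: 7 (2E)-3-bromo-2-methylprop-2-enal, via 2,3-dibromo-2-methylpropanal 6 (not isolated)
Conditions: Br2, CH2Cl2, −78 to 0 °C; then Et3N, 0 °C to rt
Reagents that add atoms: bromine, BrBr
Why: Bromine addition to the enal followed by amine-mediated dehydrobromination gives the conjugated bromoenal, the E isomer (Br trans to CHO) being the thermodynamic product.

**Step 3**
Reactants: 7 (2E)-3-bromo-2-methylprop-2-enal; 8 (E)-but-2-ene
Product: 11 (1E,3S,4S)-1-bromo-2,4-dimethylhexa-1,5-dien-3-ol, via crotylpotassium 9 (not isolated), via crotyldiisopinocampheylborane 10 (not isolated)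
Conditions: 8, n-BuLi, KOt-Bu, THF, −78 to −45 °C; (−)-Ipc2BOMe, −78 °C; BF3·OEt2; 7, −78 °C; then NaOH, H2O2
Reagents that add atoms: none
Why: Brown crotylboration through a chair Zimmerman–Traxler transition state: the (E)-crotyl group gives the Cd/Ce anti relationship and the isopinocampheyl groups from (+)-α-pinene direct attack to the Si face of the aldehyde (Cd S, Ce S).

**Step 4**
Reactants: 11 (1E,3S,4S)-1-bromo-2,4-dimethylhexa-1,5-dien-3-ol
Product: 12 {[(1E,3S,4S)-1-bromo-2,4-dimethylhexa-1,5-dien-3-yl]oxy}(tert-butyl)dimethylsilane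
Conditions: TBSOTf, 2,6-lutidine, CH2Cl2, −78 to 0 °C
Reagents that add atoms: tert-butyldimethylsilyl trifluoromethanesulfonate, CC(C)(C)[Si](C)(C)OS(=O)(=O)C(F)(F)F
Why: Standard silylation of a hindered secondary allylic alcohol with the silyl triflate; no stereocentre is touched.

**Step 5**
Reactants: 12 {[(1E,3S,4S)-1-bromo-2,4-dimethylhexa-1,5-dien-3-yl]oxy}(tert-butyl)dimethylsilane
Product: 14 (2R,3S,4E)-5-bromo-3-[(tert-butyldimethylsilyl)oxy]-2,4-dimethylpent-4-enal, via vicinal diol 13 (not isolated)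
Conditions: OsO4 (2 mol%), NaIO4, 2,6-lutidine, dioxane/H2O, rt
Reagents that add atoms: osmium tetroxide, O=[Os](=O)(=O)=O; sodium periodate, [Na+].[O-]I(=O)(=O)=O (refills the oxo ligands)
Why: Lemieux–Johnson cleavage: the monosubstituted terminal alkene is dihydroxylated much faster than the electron-poor, hindered trisubstituted bromoalkene, and the lutidine buffer keeps the α-stereocentre (Ce) from epimerising.

**Step 6**
Reactants: 4 2-ethyl-6-[(2R,3R)-3-hydroxypentan-2-yl]-3,5-dimethyl-4H-pyran-4-one; 14 (2R,3S,4E)-5-bromo-3-[(tert-butyldimethylsilyl)oxy]-2,4-dimethylpent-4-enal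
Product: 16 2-[(2S,3S,4S,5S,6E)-7-bromo-5-[(tert-butyldimethylsilyl)oxy]-3-hydroxy-4,6-dimethylhept-6-en-2-yl]-6-[(2R,3R)-3-hydroxypentan-2-yl]-3,5-dimethyl-4H-pyran-4-one, via dilithium dianion 15 (not isolated)
Conditions: LiN(i-Pr)2 (2.2 equiv), THF, −78 °C; then 14, −78 °C; AcOH, −78 °C
Reagents that add atoms: none
Why: Lateral lithiation–aldol of a 2-ethyl-4-pyranone: after the alkoxide forms, the second equivalent of base removes the unhindered ethyl CH2 proton, and the dienolate adds through an open transition state to the Felkin–Anh face of 14 (Cf–OH syn to the Ce methyl and anti to the Cd silyloxy group, both preferences reinforcing in a 2,3-anti aldehyde) with the aldehyde chain anti to the pyran ring, giving Cf/Cg anti (Cf S, Cg S).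

**Step 7**
Reactants: 1 2,6-diethyl-3,5-dimethyl-4H-pyran-4-one
Product: 18 rac-2-(1-chloroethyl)-6-ethyl-3,5-dimethyl-4H-pyran-4-one, via lithium dienolate 17 (not isolated)
Conditions: LiN(SiMe3)2, THF, −78 °C; cannulate into C2Cl6, THF, −78 °C
Reagents that add atoms: hexachloroethane, ClC(Cl)(Cl)C(Cl)(Cl)Cl
Why: Electrophilic chlorination of the lateral dienolate at its exocyclic carbon; inverse addition keeps the more acidic product away from unreacted dienolate, and a racemate is acceptable because step 8 is enantioconvergent.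

**Step 8**
Reactants: 16 (alkenyl bromide above); 18 rac-2-(1-chloroethyl)-6-ethyl-3,5-dimethyl-4H-pyran-4-one
Product: 19 2-[(2S,3S,4S,5S,6E,8S)-5-[(tert-butyldimethylsilyl)oxy]-8-(6-ethyl-3,5-dimethyl-4-oxo-4H-pyran-2-yl)-3-hydroxy-4,6-dimethylnon-6-en-2-yl]-6-[(2R,3R)-3-hydroxypentan-2-yl]-3,5-dimethyl-4H-pyran-4-one
Conditions: NiCl2(dme) (10 mol%), (3aR,8aS)-indanyl bis(oxazoline) with cyclopropane-1,1-diyl bridge (11 mol%), Mn powder, NaI, DMA, 0 °C; 18 (2 equiv)
Reagents that add atoms: none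
Why: Proposed new method: zerovalent nickel adds oxidatively to the alkenyl bromide of 16 with retention of the E geometry, the alkenylnickel species captures the planar pyranone-stabilised secondary radical formed from either enantiomer of 18 by halogen abstraction, and reductive elimination from the ligand-bound trivalent nickel sets Ca as S under catalyst control while Mn powder turns the cycle over; closest known reaction type: Ni/bis(oxazoline)-catalysed enantioconvergent reductive coupling of 1-chloroethylarenes with alkenyl bromides, the pyranone taking the place of the arene (ligand antipode to be confirmed on a model coupling).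

**Step 9**
Reactants: 19 (silyl ether above)
Product: 20 2-[(2S,3S,4S,5S,6E,8S)-8-(6-ethyl-3,5-dimethyl-4-oxo-4H-pyran-2-yl)-3,5-dihydroxy-4,6-dimethylnon-6-en-2-yl]-6-[(2R,3R)-3-hydroxypentan-2-yl]-3,5-dimethyl-4H-pyran-4-one
Conditions: HF·pyridine, pyridine, THF, 0 °C to rt
Reagents that add atoms: none
Why: Buffered fluoride desilylation removes the single silyl ether without base, so the acidic lateral and allylic Ca–H and the aldol-type arms are not epimerised or cleaved.

**Compound list**
1 | 2,6-diethyl-3,5-dimethyl-4H-pyran-4-one | CCc1oc(CC)c(C)c(=O)c1C | starting material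
2 | propanal | CCC=O | starting material
3 | tert-butyl{[(2Z)-6-ethyl-2-ethylidene-3,5-dimethyl-2H-pyran-4-yl]oxy}dimethylsilane | C/C=C1\OC(CC)=C(C)C(O[Si](C)(C)C(C)(C)C)=C1C | intermediate
4 | 2-ethyl-6-[(2R,3R)-3-hydroxypentan-2-yl]-3,5-dimethyl-4H-pyran-4-one | CCc1oc([C@H](C)[C@H](O)CC)c(C)c(=O)c1C | intermediate
5 | 2-methylprop-2-enal | CC(=C)C=O | starting material
6 | 2,3-dibromo-2-methylpropanal (racemic) | O=CC(C)(Br)CBr | intermediate
7 | (2E)-3-bromo-2-methylprop-2-enal | Br/C=C(\C)C=O | intermediate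
8 | (E)-but-2-ene | C/C=C/C | starting material
9 | (E)-but-2-enylpotassium | [K+].[CH2-]/C=C/C | intermediate
10 | B-[(2E)-but-2-en-1-yl]bis[(1R,2S,3R,5R)-2,6,6-trimethylbicyclo[3.1.1]hept-3-yl]borane | C/C=C/CB([C@@H]1C[C@@H]2C[C@@H](C2(C)C)[C@H]1C)[C@@H]1C[C@@H]2C[C@@H](C2(C)C)[C@H]1C | intermediate
11 | (1E,3S,4S)-1-bromo-2,4-dimethylhexa-1,5-dien-3-ol | Br/C=C(\C)[C@@H](O)[C@@H](C)C=C | intermediate
12 | {[(1E,3S,4S)-1-bromo-2,4-dimethylhexa-1,5-dien-3-yl]oxy}(tert-butyl)dimethylsilane | Br/C=C(\C)[C@@H](O[Si](C)(C)C(C)(C)C)[C@@H](C)C=C | intermediate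
13 | (3S,4S,5E)-6-bromo-4-[(tert-butyldimethylsilyl)oxy]-3,5-dimethylhex-5-ene-1,2-diol (C2 epimers) | Br/C=C(\C)[C@@H](O[Si](C)(C)C(C)(C)C)[C@@H](C)C(O)CO | intermediate
14 | (2R,3S,4E)-5-bromo-3-[(tert-butyldimethylsilyl)oxy]-2,4-dimethylpent-4-enal | Br/C=C(\C)[C@@H](O[Si](C)(C)C(C)(C)C)[C@@H](C)C=O | intermediate
15 | dilithium dianion of 4 (alkoxide and (Z)-ethylidene pyranolate) | [Li+].[Li+].C/C=C1\OC([C@H](C)[C@H]([O-])CC)=C(C)C([O-])=C1C | intermediate
16 | 2-[(2S,3S,4S,5S,6E)-7-bromo-5-[(tert-butyldimethylsilyl)oxy]-3-hydroxy-4,6-dimethylhept-6-en-2-yl]-6-[(2R,3R)-3-hydroxypentan-2-yl]-3,5-dimethyl-4H-pyran-4-one | Br/C=C(\C)[C@@H](O[Si](C)(C)C(C)(C)C)[C@@H](C)[C@H](O)[C@H](C)c1oc([C@H](C)[C@H](O)CC)c(C)c(=O)c1C | intermediate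
17 | lithium (2Z)-6-ethyl-2-ethylidene-3,5-dimethyl-2H-pyran-4-olate | [Li+].C/C=C1\OC(CC)=C(C)C([O-])=C1C | intermediate
18 | rac-2-(1-chloroethyl)-6-ethyl-3,5-dimethyl-4H-pyran-4-one | CCc1oc(C(C)Cl)c(C)c(=O)c1C | intermediate
19 | 2-[(2S,3S,4S,5S,6E,8S)-5-[(tert-butyldimethylsilyl)oxy]-8-(6-ethyl-3,5-dimethyl-4-oxo-4H-pyran-2-yl)-3-hydroxy-4,6-dimethylnon-6-en-2-yl]-6-[(2R,3R)-3-hydroxypentan-2-yl]-3,5-dimethyl-4H-pyran-4-one | CCc1oc([C@@H](C)/C=C(\C)[C@@H](O[Si](C)(C)C(C)(C)C)[C@@H](C)[C@H](O)[C@H](C)c2oc([C@H](C)[C@H](O)CC)c(C)c(=O)c2C)c(C)c(=O)c1C | intermediate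
20 | 2-[(2S,3S,4S,5S,6E,8S)-8-(6-ethyl-3,5-dimethyl-4-oxo-4H-pyran-2-yl)-3,5-dihydroxy-4,6-dimethylnon-6-en-2-yl]-6-[(2R,3R)-3-hydroxypentan-2-yl]-3,5-dimethyl-4H-pyran-4-one | CCc1oc([C@@H](C)/C=C(\C)[C@@H](O)[C@@H](C)[C@H](O)[C@H](C)c2oc([C@H](C)[C@H](O)CC)c(C)c(=O)c2C)c(C)c(=O)c1C | target

**Step count**
Total: 9 steps. Longest linear sequence: 7 steps (2, 3, 4, 5, 6, 8, 9).

**Three steps most likely to fail**

Step 1. The risks are that propanal reacts sluggishly in the SiCl4 system, that the anti selectivity or ee is low for a methylenepyran nucleophile, and that the sense of induction is assigned only by analogy. The fallback sets out from 1 and 2 and comes back at 4. Compound 1 is deprotonated with LiN(SiMe3)2 in THF at −78 °C and treated with propanal; after removal of the syn isomer this gives racemic anti aldol rac-2-ethyl-6-(3-hydroxypentan-2-yl)-3,5-dimethyl-4H-pyran-4-one F1. Candida antarctica lipase B with vinyl acetate then acylates only the (3R)-carbinol (large α-branched group against ethyl, as the Kazlauskas rule predicts) to give (2R,3R)-2-(6-ethyl-3,5-dimethyl-4-oxo-4H-pyran-2-yl)pentan-3-yl acetate F2, which is separated from the untouched (2S,3S)-alcohol. K2CO3 in MeOH returns 4. This replaces catalytic face selection by a resolution and costs at most half the material.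

Step 6. The risks are low Cf/Cg simple diastereoselectivity from the aggregated lithium dianion, an imperfect Felkin ratio, and retro-aldol on warming. The fallback sets out from 4 and comes back at 20. Compound 4 with TBSOTf (2.5 equiv) and Et3N gives the bis-silylated methylenepyran (2Z)-4-(tert-butyldimethylsilyloxy)-6-[(2R,3R)-3-(tert-butyldimethylsilyloxy)pentan-2-yl]-2-ethylidene-3,5-dimethyl-2H-pyran F3. A BF3·OEt2-promoted vinylogous Mukaiyama aldol of F3 with 14 at −78 °C (open transition state, where Felkin and 1,3-anti induction are strongest) gives the Ci-silylated analogue of 16 F4. F4 is coupled with 18 exactly as in step 8 to give the bis-silyl ether of 20 F5, and HF·pyridine removes both silyl groups to give 20.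

Step 8. The risks are that the pyranone-stabilised radical is captured with poor enantiocontrol, that homocoupling competes, and that the ligand sense is unknown for this substrate class. The fallback sets out from 18 and 16 and comes back at 19. DBU eliminates HCl from 18 to give 2-ethenyl-6-ethyl-3,5-dimethyl-4H-pyran-4-one F6. A nickel hydride catalysed enantioselective Markovnikov hydroalkenylation of F6 with the alkenyl bromide 16 (NiBr2(dme), chiral bis(imidazoline) ligand, (MeO)2MeSiH, KF, DMA, rt) then gives 19. Here the C–Ni bond at Ca arises by hydride insertion into the vinyl group and not by halogen abstraction.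

**Further compounds**
F1 | step 1 | rac-2-ethyl-6-[(2R*,3R*)-3-hydroxypentan-2-yl]-3,5-dimethyl-4H-pyran-4-one | CCc1oc([C@H](C)[C@H](O)CC)c(C)c(=O)c1C.CCc1oc([C@@H](C)[C@@H](O)CC)c(C)c(=O)c1C
F2 | step 1 | (2R,3R)-2-(6-ethyl-3,5-dimethyl-4-oxo-4H-pyran-2-yl)pentan-3-yl acetate | CCc1oc([C@H](C)[C@H](OC(C)=O)CC)c(C)c(=O)c1C
F3 | step 6 | (2Z)-4-(tert-butyldimethylsilyloxy)-6-[(2R,3R)-3-(tert-butyldimethylsilyloxy)pentan-2-yl]-2-ethylidene-3,5-dimethyl-2H-pyran | C/C=C1\OC([C@H](C)[C@H](O[Si](C)(C)C(C)(C)C)CC)=C(C)C(O[Si](C)(C)C(C)(C)C)=C1C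
F4 | step 6 | 2-[(2S,3S,4S,5S,6E)-7-bromo-5-(tert-butyldimethylsilyloxy)-3-hydroxy-4,6-dimethylhept-6-en-2-yl]-6-[(2R,3R)-3-(tert-butyldimethylsilyloxy)pentan-2-yl]-3,5-dimethyl-4H-pyran-4-one | Br/C=C(\C)[C@@H](O[Si](C)(C)C(C)(C)C)[C@@H](C)[C@H](O)[C@H](C)c1oc([C@H](C)[C@H](O[Si](C)(C)C(C)(C)C)CC)c(C)c(=O)c1C
F5 | step 6 | bis(tert-butyldimethylsilyl) ether of 20 at the Cd and Ci oxygens | CCc1oc([C@@H](C)/C=C(\C)[C@@H](O[Si](C)(C)C(C)(C)C)[C@@H](C)[C@H](O)[C@H](C)c2oc([C@H](C)[C@H](O[Si](C)(C)C(C)(C)C)CC)c(C)c(=O)c2C)c(C)c(=O)c1C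
F6 | step 8 | 2-ethenyl-6-ethyl-3,5-dimethyl-4H-pyran-4-one | CCc1oc(C=C)c(C)c(=O)c1C
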